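**Plan**

- Retrosynthesis: the flavanone heterocycle is opened at O1–C2 (oxa-Michael) and C2–C3 (Knoevenagel), and the resulting aryl aldehyde is traced back to an aryl bromide. Flavone ring A is then cut at C7–C8 and C4a–C5 into a 2-benzyl-4-pyrone and a malonyl unit. The pyrone is opened at its ring C–O bond to a 1,3,5-triketone, which is cut between the diketone methyl carbon and the arylacetyl carbonyl.
- Forward order: the 4-pyrone (future flavone ring C) is made first, flavone ring A is annulated onto it, the bromide becomes the aldehyde, the phloroglucinol ketoester is attached, and the flavanone heterocycle closes last.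
- Stereochemistry: the only stereocentre, flavanone C2 (S), is set by a cinchona-thiourea-catalysed oxa-Michael closure; the acid decarboxylation in the same flask and the neutral hydrogenolysis that follow are not expected to disturb it.
- Enabling feature: flavone ring A is a phloroglucinol ring fused to the 4-pyrone ring C. Its aryl-bearing C8 maps onto the benzylic carbon of a 2-benzyl-4-pyrone, C4a onto pyrone C3, and C5–C6–C7 with O5 and O7 onto one malonyl three-carbon unit, so ring A can be built onto a pyrone that already carries the biaryl bond.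

Key step: step 5

Assumption: the thiourea derived from 9-amino(9-deoxy)epiquinidine is taken to give the 2S series in step 11; if a test cyclisation shows the opposite sense, the quinine-derived pseudoenantiomer replaces it with nothing else changed.

**Route**

Step 1
Reactants: 1 4'-benzyloxyacetophenone
Product: 2 diketone 1-[4-(benzyloxy)phenyl]butane-1,3-dione
Conditions: NaH (2.5 equiv), EtOAc (4 equiv), THF, reflux; aq. HCl
Reagents that add atoms: ethyl acetate, CCOC(C)=O
Why: Crossed Claisen condensation in which the sodium enolate of the aryl methyl ketone is acetylated by ethyl acetate and the equilibrium is pulled over by formation of the stabilised diketonate.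

Step 2
Reactants: 3 (5-bromo-2-hydroxyphenyl)acetic acid
Product: 4 benzyl [2-(benzyloxy)-5-bromophenyl]acetate
Conditions: BnBr (2.3 equiv), K2CO3 (3 equiv), DMF, 60 °C
Reagents that add atoms: benzyl bromide, BrCc1ccccc1
Why: Williamson etherification of the phenoxide and SN2 alkylation of the carboxylate in one operation, which protects the phenol and supplies the ester needed as acyl donor without a separate esterification.

Step 3
Reactants: 2 diketone 1-[4-(benzyloxy)phenyl]butane-1,3-dione (2 equiv); 4 benzyl [2-(benzyloxy)-5-bromophenyl]acetate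
Product: 5 triketone 1-[2-(benzyloxy)-5-bromophenyl]-6-[4-(benzyloxy)phenyl]hexane-2,4,6-trione
Conditions: LiN(i-Pr)2 (4 equiv), THF, −78 → 0 °C; then 4, −78 → 0 °C; aq. HCl
Reagents that add atoms: none
Why: Claisen-type acylation of a 1,3-diketone dianion, whose terminal carbanion is the more nucleophilic site and adds to the ester carbonyl; the excess dianion takes up the acidic proton of the triketone and offsets loss of ester by enolisation.

Step 4
Reactants: 5 triketone 1-[2-(benzyloxy)-5-bromophenyl]-6-[4-(benzyloxy)phenyl]hexane-2,4,6-trione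
Product: 6 pyrone 2-[2-(benzyloxy)-5-bromobenzyl]-6-[4-(benzyloxy)phenyl]-4H-pyran-4-one
Conditions: TsOH·H2O (0.2 equiv), toluene, reflux, Dean–Stark
Reagents that add atoms: none
Why: Acid-catalysed cyclodehydration of a 1,3,5-triketone, in which a terminal enol oxygen adds to the other terminal carbonyl and loss of water gives the 4-pyrone; the benzyl ethers and the aryl bromide tolerate catalytic sulfonic acid.

Step 5
Reactants: 6 pyrone 2-[2-(benzyloxy)-5-bromobenzyl]-6-[4-(benzyloxy)phenyl]-4H-pyran-4-one; 7 bis(2,4,6-trichlorophenyl) malonate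
Product: 9 flavone 8-[2-(benzyloxy)-5-bromophenyl]-2-[4-(benzyloxy)phenyl]-5,7-dihydroxy-4H-chromen-4-one, via β-keto trichlorophenyl ester 8 (not isolated)
Conditions: LiN(SiMe3)2 (4 equiv), THF, −78 °C; then 7 (1.1 equiv), −78 → 23 °C, then 60 °C; aq. HCl
Reagents that add atoms: none
Why: Proposed new method: LiN(SiMe3)2 removes a benzylic proton of 6 (the anion is delocalised into the bromoaryl ring and, as a dienolate, onto the pyrone carbonyl, the way 2-alkyl-4-pyrones are known to be metalated and to react at the exocyclic carbon), and this carbanion is C-acylated by active ester 7, directly or via the aryloxycarbonylketene that 7 forms by E1cB loss of trichlorophenoxide, which creates C7–C8 and β-keto ester 8. Further base converts 8, with loss of the second trichlorophenoxide, into an acylketene whose enolate is a dienylketene reaching from pyrone C3 to the ketene carbon; six-electron electrocyclisation, equivalent to a 6-exo-trig Claisen-type attack of dienolate carbon C3 on the acyl carbon, forms C4a–C5 and closes the six-membered carbocycle, and two enolisations aromatise it to the 5,7-dihydroxy ring A. The closest known reaction types are the cyclocondensation of bis(2,4,6-trichlorophenyl) malonates with 1,3-dinucleophiles to 4-hydroxy-2-pyrones and 4-hydroxyquinolones and the electrocyclic closure of dienylketenes to phenols in ketene benzannulations; neither has been used to build a benzene ring onto a 4-pyrone. No stereocentre is formed. The step requires acylation at carbon and ring closure through carbon: the delocalised carbanion is soft, the oxygen that lets ordinary ketones close to 2-pyrones is here the pyrone ring oxygen and cannot attack, pyrone C3 is the only nucleophilic atom within six-membered reach, and acylation at C3 first followed by closure at the benzylic carbon would give the same product, so the aryl group can end up only on C8. The aryl bromide and the benzyl ethers are inert to the silylamide base.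

Step 6
Reactants: 9 flavone 8-[2-(benzyloxy)-5-bromophenyl]-2-[4-(benzyloxy)phenyl]-5,7-dihydroxy-4H-chromen-4-one
Product: 10 flavone 5,7-bis(benzyloxy)-8-[2-(benzyloxy)-5-bromophenyl]-2-[4-(benzyloxy)phenyl]-4H-chromen-4-one
Conditions: BnBr (3 equiv), K2CO3 (4 equiv), n-Bu4NI (0.1 equiv), DMF, 70 °C
Reagents that add atoms: benzyl bromide, BrCc1ccccc1
Why: Williamson etherification, with heat and excess reagent to alkylate the hydrogen-bonded 5-OH as well, so that no acidic phenol remains to interfere with the amine-catalysed steps that follow.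

Step 7
Reactants: 10 flavone 5,7-bis(benzyloxy)-8-[2-(benzyloxy)-5-bromophenyl]-2-[4-(benzyloxy)phenyl]-4H-chromen-4-one
Product: 11 aldehyde 4-(benzyloxy)-3-{5,7-bis(benzyloxy)-2-[4-(benzyloxy)phenyl]-4-oxo-4H-chromen-8-yl}benzaldehyde
Conditions: Pd(OAc)2 (3 mol%), di(1-adamantyl)-n-butylphosphine (9 mol%), TMEDA (1 equiv), CO/H2 (1:1, 5 bar), toluene, 100 °C
Reagents that add atoms: carbon monoxide, [C-]#[O+]
Why: Palladium-catalysed reductive carbonylation (formylation) of an aryl bromide with synthesis gas: oxidative addition to zerovalent palladium, CO insertion and hydrogenolysis of the acylpalladium; the bromide is unhindered and the pyrone carbonyl and benzyl ethers are spectators.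

Step 8
Reactants: 12 2',4',6'-trihydroxyacetophenone
Product: 13 ketone 1-[2,4-bis(benzyloxy)-6-hydroxyphenyl]ethanone
Conditions: BnBr (2.05 equiv), K2CO3 (2.2 equiv), DMF, 23 °C
Reagents that add atoms: benzyl bromide, BrCc1ccccc1
Why: Selective Williamson etherification: the para hydroxyl and one ortho hydroxyl are alkylated, while the remaining ortho hydroxyl is held in a hydrogen bond to the acetyl carbonyl and stays free.

Step 9
Reactants: 13 ketone 1-[2,4-bis(benzyloxy)-6-hydroxyphenyl]ethanone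
Product: 14 tert-butyl 3-[2,4-bis(benzyloxy)-6-hydroxyphenyl]-3-oxopropanoate
Conditions: LiN(SiMe3)2 (3.2 equiv), THF, −78 °C; Boc2O (1.1 equiv), −78 → 0 °C; aq. HCl (1 M, 0 °C)
Reagents that add atoms: di-tert-butyl dicarbonate, CC(C)(C)OC(=O)OC(=O)OC(C)(C)C
Why: Claisen-type C-carboxylation of a ketone enolate: in the phenoxide–enolate dianion the enolate carbon is the more reactive nucleophile towards Boc2O, and the third equivalent of base takes up the acidic proton of the β-keto ester.

Step 10
Reactants: 11 aldehyde 4-(benzyloxy)-3-{5,7-bis(benzyloxy)-2-[4-(benzyloxy)phenyl]-4-oxo-4H-chromen-8-yl}benzaldehyde; 14 tert-butyl 3-[2,4-bis(benzyloxy)-6-hydroxyphenyl]-3-oxopropanoate (1.2 equiv)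
Product: 15 alkylidene ketoester tert-butyl 2-[2,4-bis(benzyloxy)-6-hydroxybenzoyl]-3-(4-(benzyloxy)-3-{5,7-bis(benzyloxy)-2-[4-(benzyloxy)phenyl]-4-oxo-4H-chromen-8-yl}phenyl)prop-2-enoate (E/Z mixture)
Conditions: piperidine (0.2 equiv), AcOH (0.2 equiv), 4 Å MS, toluene, 23 °C
Reagents that add atoms: none
Why: Knoevenagel condensation under piperidinium acetate catalysis; the bulky tert-butyl ester slows uncatalysed closure of the phenol onto the new alkylidene, so the open-chain acceptor should be isolable.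

Step 11
Reactants: 15 alkylidene ketoester (E/Z mixture)
Product: 17 flavanone (2S)-5,7-bis(benzyloxy)-2-(4-(benzyloxy)-3-{5,7-bis(benzyloxy)-2-[4-(benzyloxy)phenyl]-4-oxo-4H-chromen-8-yl}phenyl)chroman-4-one, via chromanone tert-butyl ester 16 (not isolated)
Conditions: thiourea from 9-amino(9-deoxy)epiquinidine and 3,5-bis(trifluoromethyl)phenyl isothiocyanate (10 mol%), toluene, −25 °C; then TsOH·H2O (1 equiv), 80 °C
Reagents that add atoms: none
Why: Bifunctional cinchona-thiourea-catalysed intramolecular oxa-Michael addition: the thiourea binds the β-keto ester while the quinuclidine activates the phenol, which adds 6-endo-trig to one face of the alkylidene and fixes C2 as S; acid then cleaves the tert-butyl ester and the β-keto acid decarboxylates without involving C2.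

Step 12
Reactants: 17 flavanone (2S)-5,7-bis(benzyloxy)-2-(4-(benzyloxy)-3-{5,7-bis(benzyloxy)-2-[4-(benzyloxy)phenyl]-4-oxo-4H-chromen-8-yl}phenyl)chroman-4-one
Product: 18 target (2S)-5,7-dihydroxy-2-{3-[5,7-dihydroxy-2-(4-hydroxyphenyl)-4-oxo-4H-chromen-8-yl]-4-hydroxyphenyl}chroman-4-one
Conditions: H2 (1 atm), Pd/C (10 wt% Pd), THF/MeOH, 23 °C
Reagents that add atoms: none
Why: Catalytic hydrogenolysis of six aryl benzyl ethers under neutral conditions, which offer neither acid nor base for retro-oxa-Michael racemisation and, at low pressure with monitoring, should leave the flavone C2=C3 bond and the flavanone C2–O bond intact.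

**Compound list**

1 | 4'-benzyloxyacetophenone | CC(=O)c1ccc(OCc2ccccc2)cc1 | starting material
2 | 1-[4-(benzyloxy)phenyl]butane-1,3-dione | CC(=O)CC(=O)c1ccc(OCc2ccccc2)cc1 | intermediate
3 | (5-bromo-2-hydroxyphenyl)acetic acid | OC(=O)Cc1cc(Br)ccc1O | starting material
4 | benzyl [2-(benzyloxy)-5-bromophenyl]acetate | O=C(Cc1cc(Br)ccc1OCc1ccccc1)OCc1ccccc1 | intermediate
5 | 1-[2-(benzyloxy)-5-bromophenyl]-6-[4-(benzyloxy)phenyl]hexane-2,4,6-trione (keto/enol mixture) | O=C(Cc1cc(Br)ccc1OCc1ccccc1)CC(=O)CC(=O)c1ccc(OCc2ccccc2)cc1 | intermediate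
6 | 2-[2-(benzyloxy)-5-bromobenzyl]-6-[4-(benzyloxy)phenyl]-4H-pyran-4-one | O=c1cc(Cc2cc(Br)ccc2OCc2ccccc2)oc(-c2ccc(OCc3ccccc3)cc2)c1 | intermediate
7 | bis(2,4,6-trichlorophenyl) malonate | O=C(CC(=O)Oc1c(Cl)cc(Cl)cc1Cl)Oc1c(Cl)cc(Cl)cc1Cl | starting material
8 | 2,4,6-trichlorophenyl 4-[2-(benzyloxy)-5-bromophenyl]-4-{6-[4-(benzyloxy)phenyl]-4-oxo-4H-pyran-2-yl}-3-oxobutanoate (racemic at the labile C4; not isolated) | O=C(CC(=O)C(c1cc(Br)ccc1OCc1ccccc1)c1cc(=O)cc(-c2ccc(OCc3ccccc3)cc2)o1)Oc1c(Cl)cc(Cl)cc1Cl | intermediate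
9 | 8-[2-(benzyloxy)-5-bromophenyl]-2-[4-(benzyloxy)phenyl]-5,7-dihydroxy-4H-chromen-4-one | O=c1cc(-c2ccc(OCc3ccccc3)cc2)oc2c(-c3cc(Br)ccc3OCc3ccccc3)c(O)cc(O)c12 | intermediate
10 | 5,7-bis(benzyloxy)-8-[2-(benzyloxy)-5-bromophenyl]-2-[4-(benzyloxy)phenyl]-4H-chromen-4-one | O=c1cc(-c2ccc(OCc3ccccc3)cc2)oc2c(-c3cc(Br)ccc3OCc3ccccc3)c(OCc3ccccc3)cc(OCc3ccccc3)c12 | intermediate
11 | 4-(benzyloxy)-3-{5,7-bis(benzyloxy)-2-[4-(benzyloxy)phenyl]-4-oxo-4H-chromen-8-yl}benzaldehyde | O=Cc1ccc(OCc2ccccc2)c(-c2c(OCc3ccccc3)cc(OCc3ccccc3)c3c(=O)cc(-c4ccc(OCc5ccccc5)cc4)oc23)c1 | intermediate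
12 | 2',4',6'-trihydroxyacetophenone | CC(=O)c1c(O)cc(O)cc1O | starting material
13 | 1-[2,4-bis(benzyloxy)-6-hydroxyphenyl]ethanone | CC(=O)c1c(O)cc(OCc2ccccc2)cc1OCc1ccccc1 | intermediate
14 | tert-butyl 3-[2,4-bis(benzyloxy)-6-hydroxyphenyl]-3-oxopropanoate | CC(C)(C)OC(=O)CC(=O)c1c(O)cc(OCc2ccccc2)cc1OCc1ccccc1 | intermediate
15 | tert-butyl 2-[2,4-bis(benzyloxy)-6-hydroxybenzoyl]-3-(4-(benzyloxy)-3-{5,7-bis(benzyloxy)-2-[4-(benzyloxy)phenyl]-4-oxo-4H-chromen-8-yl}phenyl)prop-2-enoate (E/Z mixture) | CC(C)(C)OC(=O)C(=Cc1ccc(OCc2ccccc2)c(-c2c(OCc3ccccc3)cc(OCc3ccccc3)c3c(=O)cc(-c4ccc(OCc5ccccc5)cc4)oc23)c1)C(=O)c1c(O)cc(OCc2ccccc2)cc1OCc1ccccc1 | intermediate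
16 | tert-butyl (2S)-5,7-bis(benzyloxy)-2-(4-(benzyloxy)-3-{5,7-bis(benzyloxy)-2-[4-(benzyloxy)phenyl]-4-oxo-4H-chromen-8-yl}phenyl)-4-oxochromane-3-carboxylate (C3 epimerisable; not isolated) | O=C1C(C(=O)OC(C)(C)C)[C@@H](c2ccc(OCc3ccccc3)c(-c3c(OCc4ccccc4)cc(OCc4ccccc4)c4c(=O)cc(-c5ccc(OCc6ccccc6)cc5)oc34)c2)Oc2cc(OCc3ccccc3)cc(OCc3ccccc3)c21 | intermediate
17 | (2S)-5,7-bis(benzyloxy)-2-(4-(benzyloxy)-3-{5,7-bis(benzyloxy)-2-[4-(benzyloxy)phenyl]-4-oxo-4H-chromen-8-yl}phenyl)chroman-4-one | O=C1C[C@@H](c2ccc(OCc3ccccc3)c(-c3c(OCc4ccccc4)cc(OCc4ccccc4)c4c(=O)cc(-c5ccc(OCc6ccccc6)cc5)oc34)c2)Oc2cc(OCc3ccccc3)cc(OCc3ccccc3)c21 | intermediate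
18 | (2S)-5,7-dihydroxy-2-{3-[5,7-dihydroxy-2-(4-hydroxyphenyl)-4-oxo-4H-chromen-8-yl]-4-hydroxyphenyl}chroman-4-one | O=C1C[C@@H](c2ccc(O)c(-c3c(O)cc(O)c4c(=O)cc(-c5ccc(O)cc5)oc34)c2)Oc2cc(O)cc(O)c21 | target

**Step count and risks**

Total: 12 steps. Longest linear sequence: 9 steps (steps 1, 3, 4, 5, 6, 7, 10, 11, 12, from 1 to 18).

Steps most likely to fail:

1. Step 5. Proton transfer from the acidic malonate CH2 to the benzylic carbanion, attack of the silylamide on the active ester, or intermolecular trapping of the ketene could outrun C-acylation and ring closure. The fallback uses known chemistry, sets out from ketone 13 and returns at aldehyde 11. Iodination ortho to the free hydroxyl with N-iodosuccinimide gives 1-[4,6-bis(benzyloxy)-2-hydroxy-3-iodophenyl]ethanone F1. Claisen–Schmidt condensation with 4-(benzyloxy)benzaldehyde (KOH, EtOH/THF) gives (E)-1-[4,6-bis(benzyloxy)-2-hydroxy-3-iodophenyl]-3-[4-(benzyloxy)phenyl]prop-2-en-1-one F2. Oxidative cyclisation with catalytic iodine in DMSO at 120 °C gives 5,7-bis(benzyloxy)-2-[4-(benzyloxy)phenyl]-8-iodo-4H-chromen-4-one F3. Suzuki–Miyaura coupling (Pd(OAc)2, SPhos, K3PO4, toluene/H2O, 90 °C) with 4-(benzyloxy)-3-(4,4,5,5-tetramethyl-1,3,2-dioxaborolan-2-yl)benzaldehyde F4, made from commercial 4-(benzyloxy)-3-bromobenzaldehyde with B2pin2, Pd(dppf)Cl2 and KOAc, then gives 11. In this variant ring A comes from the phloroglucinol ketone and the biaryl bond is made by cross-coupling.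

2. Step 11. Uncatalysed background closure of the phenol, weak facial discrimination with so large an aryl group, or reversible ring opening during the acidic decarboxylation could erode the enantiomeric purity. The fallback sets out from bromide 10 (with ketone 13 for the partner) and returns at 17. Miyaura borylation of 10 (B2pin2, Pd(dppf)Cl2, KOAc, dioxane, 90 °C) gives 5,7-bis(benzyloxy)-8-[2-(benzyloxy)-5-(4,4,5,5-tetramethyl-1,3,2-dioxaborolan-2-yl)phenyl]-2-[4-(benzyloxy)phenyl]-4H-chromen-4-one F5. Ketone 13 and N,N-dimethylformamide dimethyl acetal give (E)-1-[2,4-bis(benzyloxy)-6-hydroxyphenyl]-3-(dimethylamino)prop-2-en-1-one F6, which HCl closes to 5,7-bis(benzyloxy)-4H-chromen-4-one F7. Rhodium-catalysed asymmetric 1,4-addition of F5 to F7 ([Rh(OH)(cod)]2, an electron-poor atropisomeric bisphosphine of the MeO-BIPHEP type in the enantiomer that gives 2S, aq. KOH, dioxane/H2O) then gives 17 directly, with C2 set by the ligand.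

3. Step 3. Proton transfer from the arylacetate to the dianion could outrun acylation, and the triketone anion could undergo aldol closure on warming. The fallback sets out from ester 4 and returns at pyrone 6; no strong base meets the arylacetyl unit. Saponification (LiOH, THF/H2O) gives [2-(benzyloxy)-5-bromophenyl]acetic acid F8, and DCC/DMAP coupling with Meldrum's acid gives 5-{2-[2-(benzyloxy)-5-bromophenyl]-1-hydroxyethylidene}-2,2-dimethyl-1,3-dioxane-4,6-dione F9. Ketone 1 is converted with trimethyl orthoformate and TsOH into 1-(benzyloxy)-4-(1,1-dimethoxyethyl)benzene F10, which loses methanol on heating with a trace of acid to give 1-(benzyloxy)-4-(1-methoxyethenyl)benzene F11. Heating F9 with F11 in toluene at 90 °C releases the acylketene, and its hetero-Diels–Alder reaction with the enol ether gives 6-[2-(benzyloxy)-5-bromobenzyl]-2-[4-(benzyloxy)phenyl]-2-methoxy-2,3-dihydro-4H-pyran-4-one F12. Elimination of methanol with TsOH gives 6.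

Further compounds
F1 | step 5 | 1-[4,6-bis(benzyloxy)-2-hydroxy-3-iodophenyl]ethanone | CC(=O)c1c(O)c(I)c(OCc2ccccc2)cc1OCc1ccccc1
F2 | step 5 | (E)-1-[4,6-bis(benzyloxy)-2-hydroxy-3-iodophenyl]-3-[4-(benzyloxy)phenyl]prop-2-en-1-one | O=C(/C=C/c1ccc(OCc2ccccc2)cc1)c1c(O)c(I)c(OCc2ccccc2)cc1OCc1ccccc1
F3 | step 5 | 5,7-bis(benzyloxy)-2-[4-(benzyloxy)phenyl]-8-iodo-4H-chromen-4-one | O=c1cc(-c2ccc(OCc3ccccc3)cc2)oc2c(I)c(OCc3ccccc3)cc(OCc3ccccc3)c12
F4 | step 5 | 4-(benzyloxy)-3-(4,4,5,5-tetramethyl-1,3,2-dioxaborolan-2-yl)benzaldehyde | O=Cc1ccc(OCc2ccccc2)c(B2OC(C)(C)C(C)(C)O2)c1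
F5 | step 11 | 5,7-bis(benzyloxy)-8-[2-(benzyloxy)-5-(4,4,5,5-tetramethyl-1,3,2-dioxaborolan-2-yl)phenyl]-2-[4-(benzyloxy)phenyl]-4H-chromen-4-one | CC1(C)OB(c2ccc(OCc3ccccc3)c(-c3c(OCc4ccccc4)cc(OCc4ccccc4)c4c(=O)cc(-c5ccc(OCc6ccccc6)cc5)oc34)c2)OC1(C)C
F6 | step 11 | (E)-1-[2,4-bis(benzyloxy)-6-hydroxyphenyl]-3-(dimethylamino)prop-2-en-1-one | CN(C)/C=C/C(=O)c1c(O)cc(OCc2ccccc2)cc1OCc1ccccc1
F7 | step 11 | 5,7-bis(benzyloxy)-4H-chromen-4-one | O=c1ccoc2cc(OCc3ccccc3)cc(OCc3ccccc3)c12
F8 | step 3 | [2-(benzyloxy)-5-bromophenyl]acetic acid | OC(=O)Cc1cc(Br)ccc1OCc1ccccc1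
F9 | step 3 | 5-{2-[2-(benzyloxy)-5-bromophenyl]-1-hydroxyethylidene}-2,2-dimethyl-1,3-dioxane-4,6-dione | CC1(C)OC(=O)C(=C(O)Cc2cc(Br)ccc2OCc2ccccc2)C(=O)O1
F10 | step 3 | 1-(benzyloxy)-4-(1,1-dimethoxyethyl)benzene | COC(C)(OC)c1ccc(OCc2ccccc2)cc1
F11 | step 3 | 1-(benzyloxy)-4-(1-methoxyethenyl)benzene | COC(=C)c1ccc(OCc2ccccc2)cc1
F12 | step 3 | 6-[2-(benzyloxy)-5-bromobenzyl]-2-[4-(benzyloxy)phenyl]-2-methoxy-2,3-dihydro-4H-pyran-4-one (racemic) | COC1(c2ccc(OCc3ccccc3)cc2)CC(=O)C=C(Cc2cc(Br)ccc2OCc2ccccc2)O1
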